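**Retrosynthetic overview**

1. Target 27 ⇐ acetylation of alcohol 26 ⇐ vinylogous Horner–Wadsworth–Emmons olefination of lactol 19 with butenolide phosphonate 24. The (Z)-hydroxymethyl olefin of the triene is carried as a butenolide ring (18) that is reduced to 19.
2. 18 ⇐ B-alkyl Suzuki–Miyaura coupling of 4-bromofuran-2(5H)-one 16 with the borane of diene 15 ⇐ methylalumination/vinylation of alkyne 13, which sets the (E)-trisubstituted olefin ⇐ propargyl anion opening of spiro-epoxide 11.
3. 11 ⇐ hydroxy acid 8 ⇐ cis-fused keto lactone 5. Raney nickel removes the ring carbonyl (as dithiolane) and the lactone CH2–O bond (as selenide), which turns the lactone CH2 into the C-methyl group.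
4. 5 ⇐ enolic keto lactone 2 + vinyl ketone 3 in one operation (Michael addition, then aldol closure). Enabling feature, with ring carbons C1 = C(OH), C2 = CH(CH3), C3–C5 = CH2, C6 = C(CH3)2: with a temporary carbonyl at C5, C1 is an aldol carbon next to C6 and C2 is 1,5 to that carbonyl; the C2-methyl and the first side-chain carbon on C1 are cis, so they can be tied as a γ-lactone whose cis-fusion places OH trans to methyl.
5. Ring order: the cyclohexane first (step 2, built on the temporary lactone ring); then the chain butenolide ring enters with 16 (step 10) and is opened in step 15; the terminal butenolide ring (step 12) is attached last.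

Key step: step 2

Remark: 3 is taken as the purchasable stabilised enone, and in step 2 whichever antipode of the acid favours the (3aR,7aR) series is used.

**Route**

Step 1
Reactants: 1 rac-3-hydroxydihydrofuran-2(3H)-one
Product: 2 3-hydroxyfuran-2(5H)-one
Conditions: Dess–Martin periodinane (1.05 equiv), CH2Cl2, 0 °C to rt
Reagents that add atoms: none
Why: Dess–Martin oxidation of the secondary α-hydroxy lactone should give the α-keto lactone, which rests as its conjugated enol 2; the stereocentre of 1 is destroyed, so the racemate is used.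

Step 2
Reactants: 2 3-hydroxyfuran-2(5H)-one; 3 4-methylpent-1-en-3-one
Product: 5 (3aR,7aR)-7a-hydroxy-7,7-dimethylhexahydro-2-benzofuran-1,6-dione, via enol Michael adduct 4 (not isolated)
Conditions: TRIP [3,3′-bis(2,4,6-triisopropylphenyl)-1,1′-binaphthyl-2,2′-diyl hydrogen phosphate] (10 mol %, antipode giving 3aR,7aR), 3 (1.5 equiv), toluene, 25 °C then 60 °C
Reagents that add atoms: none
Why: Proposed new method: the chiral phosphoric acid first joins the enol carbon C4 of 2 to the CH2 terminus of hydrogen-bonded enone 3 (acid-catalysed Michael addition) to give adduct 4, an achiral enol whose two keto enantiomers interconvert fast, and the same acid then enolises the isopropyl ketone of 4 toward its methine carbon and delivers this tetrasubstituted enol to the ring-ketone carbonyl of one keto tautomer (intramolecular aldol addition), so the CH(C)–CH2 bond and the C(OH)–C(CH3)2 bond of the new cyclohexane form in one flask. Closest known reaction types: the chiral-phosphoric-acid-catalysed Robinson-type Michael/intramolecular aldol annulation of dicarbonyl donors with vinyl ketones and the amine-catalysed Michael/aldol domino of enolic cyclic 1,2-diones with enals. The carbocycle closes in the 6-(enolendo)-exo-trig mode. Relative configuration is substrate-controlled: the new six-membered ring can only be cis-fused to the γ-lactone, which puts the tertiary OH (C7a) trans to the lactone CH2 on C3a, the later C-methyl group; absolute configuration at both new stereocentres is set together by the acid, which selects one keto enantiomer of 4 in a dynamic kinetic resolution. The step needs C- rather than O-attack of the enol on 3, reaction through the more substituted ketone enol and survival of the ketol: the CH2-side enol could only give a strained, reversible cyclobutanol, the quaternary C7 blocks conjugating dehydration, and the lactone keeps the acceptor a highly electrophilic 1,2-dicarbonyl.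

Step 3
Reactants: 5 (3aR,7aR)-7a-hydroxy-7,7-dimethylhexahydro-2-benzofuran-1,6-dione
Product: 6 (3aR,7aR)-7a-hydroxy-7,7-dimethylhexahydro-1H-spiro[2-benzofuran-6,2′-[1,3]dithiolan]-1-one
Conditions: HSCH2CH2SH (1.5 equiv), BF3·OEt2 (0.3 equiv), CH2Cl2, 0 °C to rt
Reagents that add atoms: ethane-1,2-dithiol SCCS
Why: Lewis-acid-mediated dithioketalisation of the only ketone (lactone and tertiary alcohol are inert) masks the carbonyl for reductive removal and blocks retro-aldol opening; no stereocentre is touched.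

Step 4
Reactants: 6 (3aR,7aR)-7a-hydroxy-7,7-dimethylhexahydro-1H-spiro[2-benzofuran-6,2′-[1,3]dithiolan]-1-one
Product: 7 (7R,8S)-7-hydroxy-6,6-dimethyl-8-[(phenylselanyl)methyl]-1,4-dithiaspiro[4.5]decane-7-carboxylic acid
Conditions: PhSeH, NaH, THF, 0 °C; then 6, DMF, 110 °C; aq. HCl work-up
Reagents that add atoms: benzeneselenol [SeH]c1ccccc1
Why: SN2 opening of the γ-lactone at its O–CH2 carbon by the soft selenolate (alkyl–oxygen cleavage of a lactone) should free the acid and place a reducible C–Se bond on the future methyl carbon; neither stereocentre is a reaction site.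

Step 5
Reactants: 7 (7R,8S)-7-hydroxy-6,6-dimethyl-8-[(phenylselanyl)methyl]-1,4-dithiaspiro[4.5]decane-7-carboxylic acid
Product: 8 (1R,6S)-1-hydroxy-2,2,6-trimethylcyclohexane-1-carboxylic acid
Conditions: Raney nickel (W-2, excess), EtOH, reflux
Reagents that add atoms: none
Why: Raney nickel hydrogenolysis of the C–S and C–Se bonds (Mozingo-type reduction) should turn the dithiolane carbon into CH2 and CH2SePh into CH3, leaving the tertiary alcohol and the acid untouched.

Step 6
Reactants: 8 (1R,6S)-1-hydroxy-2,2,6-trimethylcyclohexane-1-carboxylic acid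
Product: 9 (1R,6S)-1-(hydroxymethyl)-2,2,6-trimethylcyclohexan-1-ol
Conditions: LiAlH4, THF, reflux; aqueous NaOH work-up
Reagents that add atoms: none
Why: LiAlH4 reduction of the hindered α-hydroxy acid should give the 1,2-diol without touching either stereocentre.

Step 7
Reactants: 9 (1R,6S)-1-(hydroxymethyl)-2,2,6-trimethylcyclohexan-1-ol
Product: 11 (3R,8S)-4,4,8-trimethyl-1-oxaspiro[2.5]octane, via primary tosylate 10 (not isolated)
Conditions: TsCl, pyridine, CH2Cl2, 0 °C to rt; then K2CO3, MeOH, rt
Reagents that add atoms: none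
Why: Selective sulfonylation of the primary hydroxyl and 3-exo-tet Williamson closure by the tertiary alkoxide should give the spiro-epoxide with retention at the carbinol carbon, whose C–O bond is not broken.

Step 8
Reactants: 11 (3R,8S)-4,4,8-trimethyl-1-oxaspiro[2.5]octane
Product: 13 (1R,6S)-1-(but-3-yn-1-yl)-2,2,6-trimethylcyclohexan-1-ol, via silyl alkyne 12 (not isolated)
Conditions: CH3C≡CSiMe3, n-BuLi, TMEDA, THF, −78 to 0 °C; add 11, 0 °C to rt; then MeOH, K2CO3, rt
Reagents that add atoms: 1-(trimethylsilyl)propyne CC#C[Si](C)(C)C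
Why: The propargylic lithium reagent should open the 2,2-disubstituted epoxide at its CH2 terminus (SN2), which regenerates the tertiary alcohol with unchanged configuration, and methanolysis removes the alkynyl silane.

Step 9
Reactants: 13 (1R,6S)-1-(but-3-yn-1-yl)-2,2,6-trimethylcyclohexan-1-ol
Product: 15 (1R,6S)-2,2,6-trimethyl-1-[(3E)-3-methylhexa-3,5-dien-1-yl]cyclohexan-1-ol, via alkenylalane 14 (not isolated)
Conditions: Me3Al (3 equiv), Cp2ZrCl2 (0.3 equiv), CH2Cl2, 0 °C to rt; then CH2=CHBr, Pd(PPh3)4 (5 mol %), ZnCl2, THF, rt; aq. NaHCO3 work-up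
Reagents that add atoms: trimethylaluminium C[Al](C)C; vinyl bromide C=CBr
Why: Zirconium-catalysed syn-methylalumination of the terminal alkyne (Negishi carboalumination, the hydroxyl carried as its aluminium alkoxide) fixes the (E)-trisubstituted olefin, and palladium-catalysed coupling of the alkenylalane with vinyl bromide should proceed with retention.

Step 10
Reactants: 15 (1R,6S)-2,2,6-trimethyl-1-[(3E)-3-methylhexa-3,5-dien-1-yl]cyclohexan-1-ol; 16 4-bromofuran-2(5H)-one
Product: 18 4-{(3E)-6-[(1R,6S)-1-hydroxy-2,2,6-trimethylcyclohexyl]-4-methylhex-3-en-1-yl}furan-2(5H)-one, via B-alkyl-9-BBN borane 17 (not isolated)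
Conditions: 9-BBN-H dimer (2.2 equiv of B–H), THF, 0 °C to rt; then 16, PdCl2(dppf) (5 mol %), AsPh3, Cs2CO3, DMF/H2O, rt
Reagents that add atoms: none
Why: 9-BBN should hydroborate only the monosubstituted terminal double bond of the diene at its CH2 end, and B-alkyl Suzuki–Miyaura coupling with the β-bromo butenolide attaches the chain at C4 of the lactone; the trisubstituted olefin and the tertiary alcohol are not affected.

Step 11
Reactants: 18 4-{(3E)-6-[(1R,6S)-1-hydroxy-2,2,6-trimethylcyclohexyl]-4-methylhex-3-en-1-yl}furan-2(5H)-one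
Product: 19 4-{(3E)-6-[(1R,6S)-1-hydroxy-2,2,6-trimethylcyclohexyl]-4-methylhex-3-en-1-yl}-2,5-dihydrofuran-2-ol
Conditions: i-Bu2AlH (2.3 equiv), CH2Cl2, −78 °C; aq. Rochelle salt work-up, used crude
Reagents that add atoms: none
Why: Low-temperature i-Bu2AlH reduction should stop at the lactol, a masked (Z)-4-hydroxy enal whose olefin geometry is locked by the ring; non-acidic work-up avoids dehydration to the furan.

Step 12
Reactants: 20 1,3-dihydroxyacetone (used as its commercial dimer)
Product: 22 4-(hydroxymethyl)furan-2(5H)-one, via open-chain enoate 21 (not isolated)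
Conditions: Ph3P=CHCO2Et, CH2Cl2, rt
Reagents that add atoms: ethyl (triphenyl-λ5-phosphanylidene)acetate CCOC(=O)C=P(c1ccccc1)(c1ccccc1)c1ccccc1
Why: Wittig olefination of the activated ketone with the stabilised ylide gives an enoate whose cis hydroxymethyl group lactonises spontaneously; the two CH2OH groups are equivalent, so there is no geometry issue.

Step 13
Reactants: 22 4-(hydroxymethyl)furan-2(5H)-one
Product: 23 4-(bromomethyl)furan-2(5H)-one
Conditions: CBr4, PPh3, CH2Cl2, 0 °C
Reagents that add atoms: tetrabromomethane BrC(Br)(Br)Br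
Why: Appel bromination of the primary allylic alcohol proceeds under neutral conditions that the butenolide tolerates.

Step 14
Reactants: 23 4-(bromomethyl)furan-2(5H)-one
Product: 24 diethyl [(5-oxo-2,5-dihydrofuran-3-yl)methyl]phosphonate
Conditions: P(OEt)3, neat, 110 °C
Reagents that add atoms: triethyl phosphite CCOP(OCC)OCC
Why: Michaelis–Arbuzov reaction of the reactive allylic bromide gives the vinylogous phosphonate.

Step 15
Reactants: 19 4-{(3E)-6-[(1R,6S)-1-hydroxy-2,2,6-trimethylcyclohexyl]-4-methylhex-3-en-1-yl}-2,5-dihydrofuran-2-ol; 24 diethyl [(5-oxo-2,5-dihydrofuran-3-yl)methyl]phosphonate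
Product: 26 (2Z,5E)-8-[(1R,6S)-1-hydroxy-2,2,6-trimethylcyclohexyl]-6-methyl-2-[(2E)-3-(5-oxo-2,5-dihydrofuran-3-yl)prop-2-en-1-ylidene]oct-5-en-1-ol, via ring-opened hydroxy enal 25 (not isolated)
Conditions: 24 (2.5 equiv), LiN(SiMe3)2 (2.4 equiv), THF, −78 °C; add 19, −78 to 0 °C
Reagents that add atoms: none
Why: The lactol opens under base to the (Z)-hydroxy enal and the vinylogous phosphonate anion adds through its phosphorus-bearing carbon (Horner–Wadsworth–Emmons), which should give the (E)-disubstituted olefin while the (Z)-geometry set by the former ring is kept.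

Step 16
Reactants: 26 (2Z,5E)-8-[(1R,6S)-1-hydroxy-2,2,6-trimethylcyclohexyl]-6-methyl-2-[(2E)-3-(5-oxo-2,5-dihydrofuran-3-yl)prop-2-en-1-ylidene]oct-5-en-1-ol
Product: 27 (2Z,5E)-8-[(1R,6S)-1-hydroxy-2,2,6-trimethylcyclohexyl]-6-methyl-2-[(2E)-3-(5-oxo-2,5-dihydrofuran-3-yl)prop-2-en-1-ylidene]oct-5-en-1-yl acetate
Conditions: Ac2O, pyridine, DMAP (cat.), CH2Cl2, 0 °C
Reagents that add atoms: acetic anhydride CC(=O)OC(C)=O
Why: The primary allylic alcohol is acetylated, while the tertiary alcohol between two substituted ring carbons is too hindered to react under these conditions.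

**Compound list**

1 | rac-3-hydroxydihydrofuran-2(3H)-one (α-hydroxy-γ-butyrolactone) | O=C1OCCC1O | starting material
2 | 3-hydroxyfuran-2(5H)-one (enol form of dihydrofuran-2,3-dione) | O=C1OCC=C1O | intermediate
3 | 4-methylpent-1-en-3-one (isopropyl vinyl ketone) | C=CC(=O)C(C)C | starting material
4 | 3-hydroxy-4-(4-methyl-3-oxopentyl)furan-2(5H)-one | CC(C)C(=O)CCC1=C(O)C(=O)OC1 | intermediate
5 | (3aR,7aR)-7a-hydroxy-7,7-dimethylhexahydro-2-benzofuran-1,6-dione (cis-fused keto lactone) | O=C1OC[C@H]2CCC(=O)C(C)(C)[C@@]12O | intermediate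
6 | (3aR,7aR)-7a-hydroxy-7,7-dimethylhexahydro-1H-spiro[2-benzofuran-6,2′-[1,3]dithiolan]-1-one | O=C1OC[C@H]2CCC3(SCCS3)C(C)(C)[C@@]12O | intermediate
7 | (7R,8S)-7-hydroxy-6,6-dimethyl-8-[(phenylselanyl)methyl]-1,4-dithiaspiro[4.5]decane-7-carboxylic acid | O=C(O)[C@@]1(O)[C@@H](C[Se]c2ccccc2)CCC2(SCCS2)C1(C)C | intermediate
8 | (1R,6S)-1-hydroxy-2,2,6-trimethylcyclohexane-1-carboxylic acid | O=C(O)[C@@]1(O)[C@@H](C)CCCC1(C)C | intermediate
9 | (1R,6S)-1-(hydroxymethyl)-2,2,6-trimethylcyclohexan-1-ol | OC[C@@]1(O)[C@@H](C)CCCC1(C)C | intermediate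
10 | [(1R,6S)-1-hydroxy-2,2,6-trimethylcyclohexyl]methyl 4-methylbenzenesulfonate | Cc1ccc(cc1)S(=O)(=O)OC[C@@]1(O)[C@@H](C)CCCC1(C)C | intermediate
11 | (3R,8S)-4,4,8-trimethyl-1-oxaspiro[2.5]octane | C1O[C@@]12[C@@H](C)CCCC2(C)C | intermediate
12 | (1R,6S)-2,2,6-trimethyl-1-[4-(trimethylsilyl)but-3-yn-1-yl]cyclohexan-1-ol | C[Si](C)(C)C#CCC[C@@]1(O)[C@@H](C)CCCC1(C)C | intermediate
13 | (1R,6S)-1-(but-3-yn-1-yl)-2,2,6-trimethylcyclohexan-1-ol | C#CCC[C@@]1(O)[C@@H](C)CCCC1(C)C | intermediate
14 | dimethyl[(1E)-4-{(1R,6S)-1-[(dimethylalumanyl)oxy]-2,2,6-trimethylcyclohexyl}-2-methylbut-1-en-1-yl]alumane | C[Al](C)/C=C(\C)CC[C@@]1(O[Al](C)C)[C@@H](C)CCCC1(C)C | intermediate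
15 | (1R,6S)-2,2,6-trimethyl-1-[(3E)-3-methylhexa-3,5-dien-1-yl]cyclohexan-1-ol | C=C/C=C(\C)CC[C@@]1(O)[C@@H](C)CCCC1(C)C | intermediate
16 | 4-bromofuran-2(5H)-one | O=C1OCC(Br)=C1 | starting material
17 | 9-{(3E)-6-[(1R,6S)-1-hydroxy-2,2,6-trimethylcyclohexyl]-4-methylhex-3-en-1-yl}-9-borabicyclo[3.3.1]nonane | B1(C2CCCC1CCC2)CC/C=C(\C)CC[C@@]1(O)[C@@H](C)CCCC1(C)C | intermediate
18 | 4-{(3E)-6-[(1R,6S)-1-hydroxy-2,2,6-trimethylcyclohexyl]-4-methylhex-3-en-1-yl}furan-2(5H)-one | O=C1OCC(CC/C=C(\C)CC[C@@]2(O)[C@@H](C)CCCC2(C)C)=C1 | intermediate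
19 | 4-{(3E)-6-[(1R,6S)-1-hydroxy-2,2,6-trimethylcyclohexyl]-4-methylhex-3-en-1-yl}-2,5-dihydrofuran-2-ol (both anomers) | OC1OCC(CC/C=C(\C)CC[C@@]2(O)[C@@H](C)CCCC2(C)C)=C1 | intermediate
20 | 1,3-dihydroxyacetone | OCC(=O)CO | starting material
21 | ethyl 4-hydroxy-3-(hydroxymethyl)but-2-enoate | CCOC(=O)C=C(CO)CO | intermediate
22 | 4-(hydroxymethyl)furan-2(5H)-one | OCC1=CC(=O)OC1 | intermediate
23 | 4-(bromomethyl)furan-2(5H)-one | BrCC1=CC(=O)OC1 | intermediate
24 | diethyl [(5-oxo-2,5-dihydrofuran-3-yl)methyl]phosphonate | CCOP(=O)(OCC)CC1=CC(=O)OC1 | intermediate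
25 | (2Z,6E)-3-(hydroxymethyl)-9-[(1R,6S)-1-hydroxy-2,2,6-trimethylcyclohexyl]-7-methylnona-2,6-dienal | O=C/C=C(\CO)CC/C=C(\C)CC[C@@]1(O)[C@@H](C)CCCC1(C)C | intermediate
26 | (2Z,5E)-8-[(1R,6S)-1-hydroxy-2,2,6-trimethylcyclohexyl]-6-methyl-2-[(2E)-3-(5-oxo-2,5-dihydrofuran-3-yl)prop-2-en-1-ylidene]oct-5-en-1-ol | OC/C(=C\C=C\C1=CC(=O)OC1)CC/C=C(\C)CC[C@@]1(O)[C@@H](C)CCCC1(C)C | intermediate
27 | (2Z,5E)-8-[(1R,6S)-1-hydroxy-2,2,6-trimethylcyclohexyl]-6-methyl-2-[(2E)-3-(5-oxo-2,5-dihydrofuran-3-yl)prop-2-en-1-ylidene]oct-5-en-1-yl acetate | CC(=O)OC/C(=C\C=C\C1=CC(=O)OC1)CC/C=C(\C)CC[C@@]1(O)[C@@H](C)CCCC1(C)C | target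

**Step count and risks**

Total: 16 steps. Longest linear sequence: 13 steps (steps 1–11, 15, 16); steps 12–14 form the phosphonate branch.

Steps most likely to fail:

1. Step 2 (Proposed new method). The aldol closure may not turn over, because adduct 4 rests as its enol or drifts to a cyclic hemiketal or dihydropyran by attack of the enol oxygen on the ketone. The chiral acid may also discriminate the two keto enantiomers poorly. Fallback with established reaction types, racemic then resolved: from 2 and 3, Et3N (cat.) in CH2Cl2 gives adduct 4, which is isolated. Adduct 4 is closed by acid-mediated intramolecular aldol addition (TsOH·H2O, wet toluene, 80 °C) to the racemic cis-fused keto lactone, that is 5 together with its enantiomer (3aS,7aS)-7a-hydroxy-7,7-dimethylhexahydro-2-benzofuran-1,6-dione F1. The enantiomers are separated by preparative chromatography on a chiral stationary phase (amylose tris(3,5-dimethylphenylcarbamate)), and 5 re-enters the route at step 3.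

2. Step 8. Substitution at the neopentyl-type CH2 of 11 may be slow, because the nucleophile has to pass over the ring face. Lithium-salt-promoted rearrangement of the epoxide to carbonyl compounds, or attack through the allenyl terminus of the ambident anion, may then take over. Fallback without substitution at this carbon: from diol 9, SO3·pyridine/DMSO/i-Pr2NEt oxidation gives (1R,6S)-1-hydroxy-2,2,6-trimethylcyclohexane-1-carbaldehyde F2. Neutral Wittig olefination with Ph3P=CHCO2Et (toluene, 60 °C, to avoid base-induced α-ketol rearrangement) gives ethyl (2E)-3-[(1S,6S)-1-hydroxy-2,2,6-trimethylcyclohexyl]prop-2-enoate F3; the descriptor at C1 changes by priority only. Hydrogenation (H2, Pd/C, EtOAc) gives ethyl 3-[(1R,6S)-1-hydroxy-2,2,6-trimethylcyclohexyl]propanoate F4. i-Bu2AlH (CH2Cl2, −78 °C) gives the spiro lactol (5R,10S)-6,6,10-trimethyl-1-oxaspiro[4.5]decan-2-ol F5. Ohira–Bestmann homologation (dimethyl (1-diazo-2-oxopropyl)phosphonate, K2CO3, MeOH) of F5 gives alkyne 13, where the route is rejoined.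

3. Step 15. Under the basic conditions the ring-opened (Z)-hydroxy enal may isomerise to the (E)-enal, the ambident phosphonate anion may react through its ring γ-carbon, and the product alkoxide may add back to the trienyl lactone. Fallback that moves the last C–C bond to a cross-coupling under non-basic olefination: from lactol 19, Takai iodo-olefination (CrCl2, CHI3, THF, 0 °C) gives (1R,6S)-1-[(3E,7Z,9E)-7-(hydroxymethyl)-10-iodo-3-methyldeca-3,7,9-trien-1-yl]-2,2,6-trimethylcyclohexan-1-ol F6. Bromide 16 is converted with hexabutylditin and Pd(PPh3)4 into 4-(tributylstannyl)furan-2(5H)-one F7. Stille coupling of F6 with F7 (Pd2(dba)3, AsPh3, DMF, rt) gives alcohol 26, which continues with step 16.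

Further compounds
F1 | step 2 | (3aS,7aS)-7a-hydroxy-7,7-dimethylhexahydro-2-benzofuran-1,6-dione | O=C1OC[C@@H]2CCC(=O)C(C)(C)[C@]12O
F2 | step 8 | (1R,6S)-1-hydroxy-2,2,6-trimethylcyclohexane-1-carbaldehyde | O=C[C@@]1(O)[C@@H](C)CCCC1(C)C
F3 | step 8 | ethyl (2E)-3-[(1S,6S)-1-hydroxy-2,2,6-trimethylcyclohexyl]prop-2-enoate | CCOC(=O)/C=C/[C@@]1(O)[C@@H](C)CCCC1(C)C
F4 | step 8 | ethyl 3-[(1R,6S)-1-hydroxy-2,2,6-trimethylcyclohexyl]propanoate | CCOC(=O)CC[C@@]1(O)[C@@H](C)CCCC1(C)C
F5 | step 8 | (5R,10S)-6,6,10-trimethyl-1-oxaspiro[4.5]decan-2-ol | OC1CC[C@@]2(O1)[C@@H](C)CCCC2(C)C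
F6 | step 15 | (1R,6S)-1-[(3E,7Z,9E)-7-(hydroxymethyl)-10-iodo-3-methyldeca-3,7,9-trien-1-yl]-2,2,6-trimethylcyclohexan-1-ol | OC/C(=C\C=C\I)CC/C=C(\C)CC[C@@]1(O)[C@@H](C)CCCC1(C)C
F7 | step 15 | 4-(tributylstannyl)furan-2(5H)-one | CCCC[Sn](CCCC)(CCCC)C1=CC(=O)OC1
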